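**Strategy**

Everything rests on cutting ring A at C8–C8a and C6–C7. Ring A is a phloroglucinol in which oxygen (C5, C7, C8a) and carbon substituents (C4a, C6, C8) alternate at all six positions; this pattern maps onto a 3-alkoxy-4-prenylcyclobutenone and a prenylated siloxyalkyne. One thermal cascade builds the whole ring with its oxygens differentiated: a free hydroxyl at C8a between the two prenyl groups and two fluoride-labile ethers flanking the only ring CH, C6. The cyclobutenone therefore carries a 2-(trimethylsilyl)ethoxy group, so that chromene closure onto either prenyl group converges on one diol before C6 is aroylated.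

Key step: step 4

Remark on the chemistry: the alkoxy group of the cyclobutenone is treated as a protecting group and is chosen as 2-(trimethylsilyl)ethyl, not ethyl, because an ethyl ether ortho to the final ketone would resist cleavage once the other ortho oxygen is chelated, and the prenyl and chromene units rule out forcing Lewis acids.

**Route**

Step 1
Reactants: 1 2-(trimethylsilyl)ethanol
Product: 5 [2-(ethynyloxy)ethyl]trimethylsilane, via dichlorovinyl ether 2 (not isolated), via chloroethynyl ether 3 (not isolated), via lithium alkoxyacetylide 4 (not isolated)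
Conditions: KH, THF, 0 °C; Cl2C=CHCl, −50 °C → rt; n-BuLi (2.4 equiv), −78 → −40 °C; H2O
Reagents that add atoms: trichloroethylene, ClC=C(Cl)Cl
Why: Alkynyl ether synthesis from an alcohol and trichloroethylene: the potassium alkoxide adds to dichloroacetylene formed in situ to give 2, n-BuLi then effects dehydrochlorination to 3 and chlorine–lithium exchange to 4, and the quench protonates the acetylide.

Step 2
Reactants: 6 5-methylhex-4-enoic acid; 5 [2-(ethynyloxy)ethyl]trimethylsilane
Product: 9 4-(3-methylbut-2-en-1-yl)-3-[2-(trimethylsilyl)ethoxy]cyclobut-2-en-1-one (racemic), via acid chloride 7 (not isolated), via prenylketene 8 (not isolated)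
Conditions: (COCl)2, DMF (cat.), CH2Cl2, 0 °C → rt; concentrate; then 5 (1.5 equiv), Et3N, Et2O, rt (slow addition of 7)
Reagents that add atoms: none
Why: Dehydrochlorination of 7 gives aldoketene 8, which should undergo the regioselective ketene–alkynyl ether [2+2] cycloaddition (ketene carbonyl carbon to the unsubstituted alkyne carbon) that is the standard entry to 3-alkoxycyclobutenones; C4 is formed racemic and is erased in step 4.

Step 3
Reactants: 10 ethyl 4-methylpent-3-enoate
Product: 13 triisopropyl[(5-methylhex-4-en-1-yn-1-yl)oxy]silane, via dibromo enolate 11 (not isolated), via lithium ynolate 12 (not isolated)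
Conditions: CH2Br2, LiTMP, THF, −78 °C; then n-BuLi, −78 → 0 °C; then iPr3SiOTf, −78 °C → rt
Reagents that add atoms: dibromomethane, BrCBr; triisopropylsilyl trifluoromethanesulfonate, CC(C)[Si](OS(=O)(=O)C(F)(F)F)(C(C)C)C(C)C
Why: Kowalski ester homologation stopped at the ynolate: dibromomethyllithium adds to the ester, the dibromoketone is enolised to 11, bromine–lithium exchange with 1,2-shift of the allylic carbon gives 12, and the bulky silyl triflate should silylate 12 on oxygen.

Step 4
Reactants: 9 4-(3-methylbut-2-en-1-yl)-3-[2-(trimethylsilyl)ethoxy]cyclobut-2-en-1-one; 13 triisopropyl[(5-methylhex-4-en-1-yn-1-yl)oxy]silane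
Product: 18 2,6-bis(3-methylbut-2-en-1-yl)-3-[(triisopropylsilyl)oxy]-5-[2-(trimethylsilyl)ethoxy]phenol, via vinylketene 14 (not isolated), via vinylcyclobutenone 15 (not isolated), via dienylketene 16 (not isolated), via cyclohexadienone 17 (not isolated)
Conditions: PhMe, 110 °C, sealed tube, N2 (13, 1.3 equiv)
Reagents that add atoms: none
Why: Thermal 4π electrocyclic opening of strained cyclobutenone 9 (prenyl rotating outward) should give vinylketene 14, whose carbonyl carbon is attacked by the nucleophilic, prenyl-bearing carbon of siloxyalkyne 13 in a [2+2] cycloaddition to 15; a second, reversible 4π opening gives dienylketene 16, which closes to cyclohexadienone 17 and tautomerises to phenol 18. This is the Danheiser benzannulation of a cyclobutenone with a siloxyalkyne, applied here to a 3-alkoxy-4-alkyl cyclobutenone. Ring A is closed by a thermally allowed disrotatory 6π electrocyclisation that re-forms the C4a–C8a bond, while the two net new skeletal bonds, C8a–C8 and C6–C7, come from the [2+2] step. No stereocentre survives, because the sp3 carbons of 15 and 17 are lost on ring opening and aromatisation. The step needs head-to-tail regiochemistry, which the polarisation of the silyl ynol ether against the electrophilic ketene carbon secures, and the outward rotation of the C4 substituent holds the prenyl chain away from the ketene and so disfavours intramolecular ketene–alkene cycloaddition. The expected outcome is a phenol whose free hydroxyl (future O1) lies between the two prenyl groups and whose other two oxygens are fluoride-labile ethers flanking the single ring CH (future C6).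

Step 5
Reactants: 18 2,6-bis(3-methylbut-2-en-1-yl)-3-[(triisopropylsilyl)oxy]-5-[2-(trimethylsilyl)ethoxy]phenol
Product: 21 2,2-dimethyl-8-(3-methylbut-2-en-1-yl)-2H-chromene-5,7-diol, via 7-silyloxy chromene 19 (not isolated), via 5-silyloxy chromene 20 (not isolated)
Conditions: DDQ (1.05 equiv), PhH, 80 °C; filter, concentrate; then Bu4NF (5 equiv), DMF, 80 °C; AcOH
Reagents that add atoms: none
Why: Oxidative cyclisation of an ortho-prenylphenol with DDQ (benzylic hydride abstraction, then closure of the phenol oxygen onto the dienyl system) should give 2,2-dimethylchromenes 19 and 20, and fluoride then cleaves the triisopropylsilyl ether and, by β-elimination of ethylene and Me3SiF, the 2-(trimethylsilyl)ethyl ether of both, so that the two modes of ring closure converge on the single diol 21.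

Step 6
Reactants: 21 2,2-dimethyl-8-(3-methylbut-2-en-1-yl)-2H-chromene-5,7-diol
Product: 22 5,7-bis(methoxymethoxy)-2,2-dimethyl-8-(3-methylbut-2-en-1-yl)-2H-chromene
Conditions: MOMCl, iPr2NEt, CH2Cl2, 0 °C → rt
Reagents that add atoms: chloromethyl methyl ether, COCCl
Why: Williamson-type O-alkylation of both phenols under amine base, in which the hard electrophile should favour O- over C-alkylation of the electron-rich ring.

Step 7
Reactants: 23 4-hydroxybenzaldehyde
Product: 24 4-(methoxymethoxy)benzaldehyde
Conditions: MOMCl, iPr2NEt, CH2Cl2, 0 °C → rt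
Reagents that add atoms: chloromethyl methyl ether, COCCl
Why: Williamson-type O-alkylation of an acidic phenol, which masks the only proton that would quench the aryllithium of step 8.

Step 8
Reactants: 22 5,7-bis(methoxymethoxy)-2,2-dimethyl-8-(3-methylbut-2-en-1-yl)-2H-chromene; 24 4-(methoxymethoxy)benzaldehyde
Product: 26 [5,7-bis(methoxymethoxy)-2,2-dimethyl-8-(3-methylbut-2-en-1-yl)-2H-chromen-6-yl][4-(methoxymethoxy)phenyl]methanol (racemic), via aryllithium 25 (not isolated)
Conditions: n-BuLi, THF, 0 °C; then 24, −78 → 0 °C; H2O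
Reagents that add atoms: none
Why: Directed ortho-metalation, in which C6–H is the only ring hydrogen and lies between two methoxymethoxy groups, should give aryllithium 25 ahead of lateral deprotonation of the prenyl CH2, and 25 adds to the aldehyde; the carbinol centre is racemic and is removed in step 9.

Step 9
Reactants: 26 [5,7-bis(methoxymethoxy)-2,2-dimethyl-8-(3-methylbut-2-en-1-yl)-2H-chromen-6-yl][4-(methoxymethoxy)phenyl]methanol
Product: 27 [5,7-bis(methoxymethoxy)-2,2-dimethyl-8-(3-methylbut-2-en-1-yl)-2H-chromen-6-yl][4-(methoxymethoxy)phenyl]methanone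
Conditions: Dess–Martin periodinane, NaHCO3, CH2Cl2, 0 °C → rt
Reagents that add atoms: none
Why: Dess–Martin oxidation of a doubly benzylic secondary alcohol under bicarbonate buffering, which should leave the acetals, the chromene and the prenyl group untouched.

Step 10
Reactants: 27 [5,7-bis(methoxymethoxy)-2,2-dimethyl-8-(3-methylbut-2-en-1-yl)-2H-chromen-6-yl][4-(methoxymethoxy)phenyl]methanone
Product: 28 vismiaphenone E, [5,7-dihydroxy-2,2-dimethyl-8-(3-methylbut-2-en-1-yl)-2H-chromen-6-yl](4-hydroxyphenyl)methanone
Conditions: HCl (3 M aq), MeOH, 40 °C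
Reagents that add atoms: none
Why: Acid-catalysed acetal exchange should remove all three methoxymethyl ethers (the two ortho to the carbonyl assisted by hydrogen bonding) under conditions mild enough to spare the chromene and to avoid cyclisation of the C8 prenyl group onto the C7 hydroxyl.

**Compound list**

1 | 2-(trimethylsilyl)ethanol | C[Si](C)(C)CCO | starting material
2 | trimethyl(2-{[(E)-1,2-dichloroethenyl]oxy}ethyl)silane (not isolated) | C[Si](C)(C)CCO/C(Cl)=C\Cl | intermediate
3 | {2-[(chloroethynyl)oxy]ethyl}trimethylsilane (not isolated) | C[Si](C)(C)CCOC#CCl | intermediate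
4 | lithium [2-(trimethylsilyl)ethoxy]acetylide (not isolated) | C[Si](C)(C)CCOC#C[Li] | intermediate
5 | [2-(ethynyloxy)ethyl]trimethylsilane | C[Si](C)(C)CCOC#C | intermediate
6 | 5-methylhex-4-enoic acid | CC(C)=CCCC(=O)O | starting material
7 | 5-methylhex-4-enoyl chloride (not isolated) | CC(C)=CCCC(=O)Cl | intermediate
8 | (3-methylbut-2-enyl)ketene, 5-methylhexa-1,4-dien-1-one (not isolated) | CC(C)=CCC=C=O | intermediate
9 | 4-(3-methylbut-2-en-1-yl)-3-[2-(trimethylsilyl)ethoxy]cyclobut-2-en-1-one (racemic) | C[Si](C)(C)CCOC1=CC(=O)C1CC=C(C)C | intermediate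
10 | ethyl 4-methylpent-3-enoate | CCOC(=O)CC=C(C)C | starting material
11 | lithium 1,1-dibromo-5-methylhexa-1,4-dien-2-olate (not isolated) | CC(C)=CCC(O[Li])=C(Br)Br | intermediate
12 | lithium 5-methylhex-4-en-1-yn-1-olate (not isolated) | CC(C)=CCC#CO[Li] | intermediate
13 | triisopropyl[(5-methylhex-4-en-1-yn-1-yl)oxy]silane | CC(C)=CCC#CO[Si](C(C)C)(C(C)C)C(C)C | intermediate
14 | (3Z)-7-methyl-3-[2-(trimethylsilyl)ethoxy]octa-1,3,6-trien-1-one, alkyl chain trans to the ketene carbon (not isolated) | O=C=C/C(OCC[Si](C)(C)C)=C/CC=C(C)C | intermediate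
15 | 2-(3-methylbut-2-en-1-yl)-4-{(1Z)-5-methyl-1-[2-(trimethylsilyl)ethoxy]hexa-1,4-dien-1-yl}-3-[(triisopropylsilyl)oxy]cyclobut-2-en-1-one (racemic, not isolated) | O=C1C(CC=C(C)C)=C(O[Si](C(C)C)(C(C)C)C(C)C)C1/C(OCC[Si](C)(C)C)=C/CC=C(C)C | intermediate
16 | (3E,5Z)-9-methyl-2-(3-methylbut-2-en-1-yl)-3-[(triisopropylsilyl)oxy]-5-[2-(trimethylsilyl)ethoxy]deca-1,3,5,8-tetraen-1-one, C2 and C5 cis across C3=C4 (not isolated) | O=C=C(CC=C(C)C)/C(O[Si](C(C)C)(C(C)C)C(C)C)=C\C(OCC[Si](C)(C)C)=C\CC=C(C)C | intermediate
17 | 2,6-bis(3-methylbut-2-en-1-yl)-3-[(triisopropylsilyl)oxy]-5-[2-(trimethylsilyl)ethoxy]cyclohexa-2,4-dien-1-one (racemic, not isolated) | O=C1C(CC=C(C)C)=C(O[Si](C(C)C)(C(C)C)C(C)C)C=C(OCC[Si](C)(C)C)C1CC=C(C)C | intermediate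
18 | 2,6-bis(3-methylbut-2-en-1-yl)-3-[(triisopropylsilyl)oxy]-5-[2-(trimethylsilyl)ethoxy]phenol | Oc1c(CC=C(C)C)c(O[Si](C(C)C)(C(C)C)C(C)C)cc(OCC[Si](C)(C)C)c1CC=C(C)C | intermediate
19 | triisopropyl({2,2-dimethyl-8-(3-methylbut-2-en-1-yl)-5-[2-(trimethylsilyl)ethoxy]-2H-chromen-7-yl}oxy)silane (not isolated) | CC1(C)C=Cc2c(OCC[Si](C)(C)C)cc(O[Si](C(C)C)(C(C)C)C(C)C)c(CC=C(C)C)c2O1 | intermediate
20 | triisopropyl({2,2-dimethyl-8-(3-methylbut-2-en-1-yl)-7-[2-(trimethylsilyl)ethoxy]-2H-chromen-5-yl}oxy)silane (not isolated) | CC1(C)C=Cc2c(O[Si](C(C)C)(C(C)C)C(C)C)cc(OCC[Si](C)(C)C)c(CC=C(C)C)c2O1 | intermediate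
21 | 2,2-dimethyl-8-(3-methylbut-2-en-1-yl)-2H-chromene-5,7-diol | CC1(C)C=Cc2c(O)cc(O)c(CC=C(C)C)c2O1 | intermediate
22 | 5,7-bis(methoxymethoxy)-2,2-dimethyl-8-(3-methylbut-2-en-1-yl)-2H-chromene | CC1(C)C=Cc2c(OCOC)cc(OCOC)c(CC=C(C)C)c2O1 | intermediate
23 | 4-hydroxybenzaldehyde | O=Cc1ccc(O)cc1 | starting material
24 | 4-(methoxymethoxy)benzaldehyde | COCOc1ccc(C=O)cc1 | intermediate
25 | [5,7-bis(methoxymethoxy)-2,2-dimethyl-8-(3-methylbut-2-en-1-yl)-2H-chromen-6-yl]lithium (not isolated) | CC1(C)C=Cc2c(OCOC)c([Li])c(OCOC)c(CC=C(C)C)c2O1 | intermediate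
26 | [5,7-bis(methoxymethoxy)-2,2-dimethyl-8-(3-methylbut-2-en-1-yl)-2H-chromen-6-yl][4-(methoxymethoxy)phenyl]methanol (racemic) | CC1(C)C=Cc2c(OCOC)c(C(O)c3ccc(OCOC)cc3)c(OCOC)c(CC=C(C)C)c2O1 | intermediate
27 | [5,7-bis(methoxymethoxy)-2,2-dimethyl-8-(3-methylbut-2-en-1-yl)-2H-chromen-6-yl][4-(methoxymethoxy)phenyl]methanone | CC1(C)C=Cc2c(OCOC)c(C(=O)c3ccc(OCOC)cc3)c(OCOC)c(CC=C(C)C)c2O1 | intermediate
28 | vismiaphenone E, [5,7-dihydroxy-2,2-dimethyl-8-(3-methylbut-2-en-1-yl)-2H-chromen-6-yl](4-hydroxyphenyl)methanone (no stereocentre) | CC(C)=CCc1c(O)c(C(=O)c2ccc(O)cc2)c(O)c2c1OC(C)(C)C=C2 | target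

**Step count and risks**

Total step count: 10. Longest linear sequence: 8 steps (steps 1, 2, 4, 5, 6, 8, 9, 10).

Most likely to fail, step 4: the vinylogous-ester stabilisation of the 3-alkoxycyclobutenone may slow the first ring opening, so that the siloxyalkyne degrades before the vinylketene is captured, or the vinylketene is lost to dimerisation and to acylation of the product phenol. The fallback abandons the cycloaddition and takes ring A from phloroglucinol by classical acylphloroglucinol chemistry. It sets out from aldehyde 24 and comes back to the route at the target 28. Addition of 2,4,6-tris(methoxymethoxy)phenyllithium (from 1,3,5-tris(methoxymethoxy)benzene and n-BuLi, THF, 0 °C) to 24 would give [4-(methoxymethoxy)phenyl][2,4,6-tris(methoxymethoxy)phenyl]methanol F1. Dess–Martin oxidation would give the tetrakis(methoxymethyl) ketone F2, and HCl in MeOH would give (4-hydroxyphenyl)(2,4,6-trihydroxyphenyl)methanone F3. Condensation of F3 with 3-methylbut-2-enal (ethylenediammonium diacetate, PhMe, heat; aldol-type condensation then oxa-6π electrocyclisation through the hydroxyl para to the carbonyl) would give (5,7-dihydroxy-2,2-dimethyl-2H-chromen-6-yl)(4-hydroxyphenyl)methanone F4, to be separated from its 8-aroyl isomer. C-Prenylation of F4 at C8, the only free ring position (prenyl bromide, aqueous KOH), would give 28, in competition with O-alkylation.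

Second, step 5: over-oxidation, by a second hydride abstraction at the remaining prenyl group or at the newly formed electron-rich chromene, may outrun clean ring closure. The fallback replaces the dehydrogenative closure by electrophilic selenoetherification and selenoxide elimination. It sets out from phenol 18 and comes back at chromenes 19 and 20. PhSeCl (1.0 equiv, CH2Cl2, −78 °C) should give, by 6-endo attack of the phenol oxygen on the seleniranium ion at the tertiary carbon, the 3-(phenylselanyl)chromans: triisopropyl({2,2-dimethyl-8-(3-methylbut-2-en-1-yl)-3-(phenylselanyl)-5-[2-(trimethylsilyl)ethoxy]chroman-7-yl}oxy)silane F5 and its regioisomer with the two ether groups exchanged, F6 (both racemic). Oxidation with H2O2 (THF, 0 °C) and syn-elimination of the selenoxides towards C4 would give 19 and 20, which are then treated with Bu4NF as in step 5 to reach 21.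

Third, step 3: the carbenoid or the amide base may deprotonate the unusually acidic α-CH2 of the β,γ-unsaturated ester instead of adding to the carbonyl group, with loss of material and migration of the double bond into conjugation. The fallback reaches the same ynolate from an α,α-dibromo ester by bromine–lithium exchange, which needs no addition to an enolisable ester. It sets out from acid 6 and comes back at ynolate 12, and so at 13. Esterification (EtOH, H2SO4 cat.) would give ethyl 5-methylhex-4-enoate F7. Enolate bromination (LiN(iPr)2, THF, −78 °C; CBr4) would give ethyl 2-bromo-5-methylhex-4-enoate F8 (racemic), and a second round ethyl 2,2-dibromo-5-methylhex-4-enoate F9. Treatment of F9 with t-BuLi (4 equiv, THF, −78 → 0 °C) would give 12 by double exchange and loss of ethoxide, and iPr3SiOTf would then give 13.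

**Further compounds**

F1 | step 4 | [4-(methoxymethoxy)phenyl][2,4,6-tris(methoxymethoxy)phenyl]methanol (racemic) | COCOc1ccc(C(O)c2c(OCOC)cc(OCOC)cc2OCOC)cc1
F2 | step 4 | [4-(methoxymethoxy)phenyl][2,4,6-tris(methoxymethoxy)phenyl]methanone | COCOc1ccc(C(=O)c2c(OCOC)cc(OCOC)cc2OCOC)cc1
F3 | step 4 | (4-hydroxyphenyl)(2,4,6-trihydroxyphenyl)methanone | O=C(c1ccc(O)cc1)c1c(O)cc(O)cc1O
F4 | step 4 | (5,7-dihydroxy-2,2-dimethyl-2H-chromen-6-yl)(4-hydroxyphenyl)methanone | CC1(C)C=Cc2c(O)c(C(=O)c3ccc(O)cc3)c(O)cc2O1
F5 | step 5 | triisopropyl({2,2-dimethyl-8-(3-methylbut-2-en-1-yl)-3-(phenylselanyl)-5-[2-(trimethylsilyl)ethoxy]chroman-7-yl}oxy)silane (racemic) | CC1(C)Oc2c(CC=C(C)C)c(O[Si](C(C)C)(C(C)C)C(C)C)cc(OCC[Si](C)(C)C)c2CC1[Se]c1ccccc1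
F6 | step 5 | triisopropyl({2,2-dimethyl-8-(3-methylbut-2-en-1-yl)-3-(phenylselanyl)-7-[2-(trimethylsilyl)ethoxy]chroman-5-yl}oxy)silane (racemic) | CC1(C)Oc2c(CC=C(C)C)c(OCC[Si](C)(C)C)cc(O[Si](C(C)C)(C(C)C)C(C)C)c2CC1[Se]c1ccccc1
F7 | step 3 | ethyl 5-methylhex-4-enoate | CCOC(=O)CCC=C(C)C
F8 | step 3 | ethyl 2-bromo-5-methylhex-4-enoate (racemic) | CCOC(=O)C(Br)CC=C(C)C
F9 | step 3 | ethyl 2,2-dibromo-5-methylhex-4-enoate | CCOC(=O)C(Br)(Br)CC=C(C)C
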